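**Plan**

- Retrosynthetic cuts, in order: the C2 acetate; the side chain at C9–C11 (back to a C9 ketone); ring A at C3–C4, after reading the cis-2,3-diol as a C2=C3 alkene; then C10–C1 and C10–CH3 as two enolate alkylations.
- Enabling feature: ring B (C5–C6–C7=C8(CH3)–C9–C10) with the gem-dimethyl carbon C4 on C5 is the carvone ring with its isopropenyl carbon. A cation at C4 can therefore be captured by a three-carbon arm C1–C2=C3 on C10, with silicon on C3 fixing where the bond and the alkene end up.
- Forward: ring B is bought as (R)-carvone; methyl and a (Z)-3-silylallyl arm go onto C10; hydrochlorination and Lewis acid ionization close ring A at C3–C4 to the trans-decalin; dihydroxylation and acetonide follow. The C11–C15 chain is then joined at C9 by carbonyl addition; oxidative 1,3-transposition, reductive enol triflate formation and triflate reduction give the 7-ene with C9–H; ester and C2 acetate finish.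
- Stereochemistry: C5 from (R)-carvone; C13 from methyl (R)-3-methylglutarate; C10 by alkylation anti to the isopropenyl group; C2/C3 by α-face osmylation; C9 by axial protonation in the dissolving-metal reduction.

Key step: step 6

Remark: labdane numbering (C1–C20) is used for all bicyclic compounds and carvone numbering for the monocyclic ones. Compound 6 is drawn as its major trans epimer but is used as the C6 epimer mixture, since both epimers give the same enolate 7.

**Route**

Step 1
Reactants: 1 3-(trimethylsilyl)prop-2-yn-1-ol
Product: 2 (Z)-3-(trimethylsilyl)prop-2-en-1-ol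
Conditions: H2 (1 atm), P-2 nickel boride (Ni2B, from Ni(OAc)2·4H2O and NaBH4), ethylenediamine, EtOH, rt
Reagents that add atoms: none
Why: Catalytic cis-semihydrogenation of the silylalkyne over poisoned nickel boride delivers both hydrogens to one face and stops at the alkene, which sets the Z geometry.

Step 2
Reactants: 2 (Z)-3-(trimethylsilyl)prop-2-en-1-ol
Product: 3 (Z)-3-bromo-1-(trimethylsilyl)prop-1-ene
Conditions: CBr4, PPh3, CH2Cl2, 0 °C
Reagents that add atoms: carbon tetrabromide BrC(Br)(Br)Br
Why: Appel bromination displaces the oxyphosphonium at the primary allylic carbon by SN2 under neutral conditions, leaving the Z-vinylsilane untouched.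

Step 3
Reactants: 4 (R)-(−)-carvone
Product: 6 trans-6-methylcarvone (methyl trans to isopropenyl; minor cis epimer carried along), via kinetic lithium enolate of carvone 5 (not isolated)
Conditions: LiN(i-Pr)2 (LDA), THF, −78 °C; MeI, −78 → −20 °C
Reagents that add atoms: iodomethane CI
Why: Kinetic deprotonation of the enone takes the α' proton at C6 (cross-conjugated enolate) and SN2 methylation follows; the new C6 centre forms mainly anti to the isopropenyl group but is planarized again in step 4.

Step 4
Reactants: 6 trans-6-methylcarvone, 3 (Z)-3-bromo-1-(trimethylsilyl)prop-1-ene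
Product: 8 6-methyl-6-[(Z)-3-(trimethylsilyl)prop-2-en-1-yl]carvone (silylallyl trans and methyl cis to isopropenyl), via lithium enolate of 6-methylcarvone 7 (not isolated)
Conditions: LiN(i-Pr)2 (LDA), THF, −78 → −20 °C; 3, DMPU, −78 °C → rt
Reagents that add atoms: none
Why: Enolate alkylation (SN2 at the allylic bromide) should occur on the face opposite the neighbouring isopropenyl group, which sits pseudoaxial to avoid allylic strain with the enolate methyl, so the arm enters trans to it and fixes the quaternary centre that becomes C10 (β-methyl).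

Step 5
Reactants: 8 6-methyl-6-[(Z)-3-(trimethylsilyl)prop-2-en-1-yl]carvone
Product: 9 tertiary chloride, 5-(2-chloropropan-2-yl) analogue of 8
Conditions: HCl (g), CH2Cl2, −40 °C; volatiles removed cold, used crude
Reagents that add atoms: hydrogen chloride Cl
Why: Markovnikov ionic hydrochlorination goes through the tertiary cation of the 1,1-disubstituted alkene, which is far more nucleophilic at low temperature than the vinylsilane or the enone alkene.

Step 6
Reactants: 9 tertiary chloride
Product: 10 trans-fused bicyclic dienone (C9 ketone, C7=C8 with 8-methyl, C2=C3, 4,4-dimethyl, 10β-methyl, 5α-H)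
Conditions: TiCl4 (2.2 equiv), 2,6-di-tert-butyl-4-methylpyridine (0.2 equiv), CH2Cl2, −78 → −40 °C
Reagents that add atoms: none
Why: TiCl4 abstracts chloride from C4 to give the tertiary carbenium ion, the Z-vinylsilane on C10 attacks it through its silicon-bearing carbon C3 (forming C3–C4 and the quaternary gem-dimethyl carbon), and the resulting C2 cation, stabilized by hyperconjugation with the axial C3–Si bond, gives up the silyl group to chloride as Me3SiCl and leaves the C2=C3 alkene. The closest known reaction type is the vinylsilane-terminated cation–olefin cyclization (electrophilic ipso substitution of a vinylsilane), initiated here as in Lewis acid tert-alkylations with tertiary chlorides. Ring A closes in a 6-endo-trig mode with respect to the vinylsilane π bond. No new stereocentre is created (C4 carries two methyls and C3 ends up sp2); the trans ring fusion follows from the C5 and C10 centres already in place, whose C4 and C1 arms lie trans-diequatorial and gauche on the carvone ring, and the ring alkene is necessarily cis. The step needs attack at C3 rather than C2, which the β-silicon effect secures (attack at C2 would give a five-membered ring and an α-silyl cation), and it needs closure to outrun proton loss, 1,2-hydride shift from C5 and protodesilylation, for which the Z geometry (the C–Si bond can align with the empty orbital in a chair-like transition state), the low temperature and the hindered pyridine as proton trap are chosen. Quaternary C10 blocks enolization of the ketone, and the enone alkene, further deactivated by TiCl4 on the carbonyl, should not compete as a nucleophile.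

Step 7
Reactants: 10 trans-fused bicyclic dienone
Product: 11 2α,3α-diol of the enone
Conditions: OsO4 (2 mol %), N-methylmorpholine N-oxide, acetone/H2O, rt
Reagents that add atoms: osmium tetroxide O=[Os](=O)(=O)=O; N-methylmorpholine N-oxide C[N+]1([O-])CCOCC1; water O
Why: In this Upjohn dihydroxylation the electrophilic OsO4 should select the isolated cis-alkene over the electron-poor enone alkene and add syn from the α face, opposite the axial β-methyls on C4 and C10, which sets C2 and C3.

Step 8
Reactants: 11 2α,3α-diol of the enone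
Product: 12 2α,3α-acetonide of the enone
Conditions: Me2C(OMe)2, pyridinium p-toluenesulfonate (cat.), acetone, rt
Reagents that add atoms: 2,2-dimethoxypropane COC(C)(C)OC
Why: Acid-catalysed transketalization closes the dioxolane on the cis-diol and masks it for the organometallic, oxidative and reductive steps ahead.

Step 9
Reactants: 13 methyl (R)-3-methylglutarate (monomethyl ester, free acid at the other end)
Product: 14 methyl (R)-5-hydroxy-3-methylpentanoate
Conditions: BH3·SMe2, THF, −10 °C → rt; MeOH quench; used at once
Reagents that add atoms: none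
Why: Borane reduces the free carboxylic acid chemoselectively (through the acyloxyborane) and leaves the methyl ester, which differentiates the two ends of the glutarate without touching the stereocentre.

Step 10
Reactants: 14 methyl (R)-5-hydroxy-3-methylpentanoate
Product: 15 methyl (R)-5-[(tert-butyldimethylsilyl)oxy]-3-methylpentanoate
Conditions: TBSCl, imidazole, DMF, rt
Reagents that add atoms: tert-butyldimethylsilyl chloride CC(C)(C)[Si](C)(C)Cl
Why: Imidazole-promoted silylation of the primary alcohol, done at once to forestall lactonization of the hydroxy ester.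

Step 11
Reactants: 15 methyl (R)-5-[(tert-butyldimethylsilyl)oxy]-3-methylpentanoate
Product: 16 (S)-5-[(tert-butyldimethylsilyl)oxy]-3-methylpentan-1-ol
Conditions: LiAlH4, Et2O, 0 °C
Reagents that add atoms: none
Why: Hydride reduction of the ester to the primary alcohol, under which the silyl ether is stable.

Step 12
Reactants: 16 (S)-5-[(tert-butyldimethylsilyl)oxy]-3-methylpentan-1-ol
Product: 17 (R)-tert-butyl[(5-iodo-3-methylpentyl)oxy]dimethylsilane
Conditions: I2, PPh3, imidazole, CH2Cl2, 0 °C → rt
Reagents that add atoms: iodine II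
Why: Appel-type iodination (Garegg–Samuelsson conditions) converts the primary alcohol to the iodide by SN2 displacement of the oxyphosphonium.

Step 13
Reactants: 12 2α,3α-acetonide of the enone, 17 (R)-tert-butyl[(5-iodo-3-methylpentyl)oxy]dimethylsilane
Product: 20 C9 tertiary allylic alcohol (hydroxyl β and side chain α at C9), via alkyllithium 18 (not isolated), via alkylcerium dichloride 19 (not isolated)
Conditions: 17, t-BuLi (2.1 equiv), Et2O/pentane, −78 °C; CeCl3 (anhydrous, THF slurry), −78 °C; then 12, −78 → 0 °C; aq NH4Cl
Reagents that add atoms: none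
Why: Lithium–iodine exchange, transmetalation to the less basic organocerium and 1,2-addition to the hindered enone form C9–C11; attack is expected anti to the axial C10 methyl, but the new carbinol centre is erased in step 14.

Step 14
Reactants: 20 C9 tertiary allylic alcohol
Product: 21 15-silyloxy-2α,3α-(isopropylidenedioxy)labd-8-en-7-one
Conditions: pyridinium chlorochromate (C5H5NH)[CrO3Cl] (3 equiv), 4 Å molecular sieves, CH2Cl2, rt
Reagents that add atoms: pyridinium chlorochromate [O-][Cr](=O)(=O)Cl.c1cc[nH+]cc1
Why: In this Dauben–Babler oxidative transposition the tertiary allylic chromate ester undergoes a [3,3]-sigmatropic shift to C7 and is oxidized there, giving the tetrasubstituted 8-en-7-one.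

Step 15
Reactants: 21 15-silyloxy-2α,3α-(isopropylidenedioxy)labd-8-en-7-one
Product: 23 15-silyloxy-2α,3α-(isopropylidenedioxy)labd-7-en-7-yl trifluoromethanesulfonate (9α-H), via lithium C7–C8 enolate 22 (not isolated)
Conditions: Li (2.2 equiv), t-BuOH (1.0 equiv), NH3(l)/THF, −78 °C; NH3 evaporated; PhNTf2 (1.5 equiv), THF, 0 °C → rt
Reagents that add atoms: N-phenylbis(trifluoromethanesulfonimide) O=S(=O)(N(c1ccccc1)S(=O)(=O)C(F)(F)F)C(F)(F)F
Why: In the dissolving-metal (Birch-type) enone reduction the β-carbon C9 is protonated axially from the α face of the trans-decalin, which places the side chain equatorial (9α-H), and the regiodefined C7–C8 lithium enolate is then O-sulfonylated.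

Step 16
Reactants: 23 15-silyloxy-2α,3α-(isopropylidenedioxy)labd-7-en-7-yl trifluoromethanesulfonate
Product: 24 (13S)-15-[(tert-butyldimethylsilyl)oxy]-2α,3α-(isopropylidenedioxy)labd-7-ene
Conditions: Pd(OAc)2 (5 mol %), PPh3, HCO2H, Bu3N, DMF, 60 °C
Reagents that add atoms: none
Why: Palladium-catalysed formate reduction of the enol triflate (oxidative addition of zerovalent palladium, formate decarboxylation, reductive elimination) replaces the triflate by hydrogen with the alkene fixed at C7=C8.

Step 17
Reactants: 24 (13S)-15-[(tert-butyldimethylsilyl)oxy]-2α,3α-(isopropylidenedioxy)labd-7-ene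
Product: 25 (13S)-2α,3α-(isopropylidenedioxy)labd-7-en-15-ol
Conditions: Bu4NF, THF, rt
Reagents that add atoms: none
Why: Fluoride-mediated desilylation frees the primary alcohol while the acetonide and alkene are inert.

Step 18
Reactants: 25 (13S)-2α,3α-(isopropylidenedioxy)labd-7-en-15-ol
Product: 26 (13S)-2α,3α-(isopropylidenedioxy)labd-7-en-15-oic acid
Conditions: TEMPO (0.2 equiv), PhI(OAc)2 (2.5 equiv), MeCN/aq pH 7 buffer, rt
Reagents that add atoms: water O
Why: The oxoammonium-mediated (TEMPO/PhI(OAc)2) oxidation takes the primary alcohol through the aldehyde hydrate to the acid under conditions that spare the trisubstituted alkene and the acetonide.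

Step 19
Reactants: 26 (13S)-2α,3α-(isopropylidenedioxy)labd-7-en-15-oic acid
Product: 27 methyl (13S)-2α,3α-dihydroxylabd-7-en-15-oate
Conditions: HCl (1.25 M in MeOH), rt
Reagents that add atoms: methanol CO
Why: Fischer esterification and acid-catalysed acetonide cleavage run together in dilute methanolic HCl at room temperature, where the trisubstituted 7-ene should not migrate.

Step 20
Reactants: 27 methyl (13S)-2α,3α-dihydroxylabd-7-en-15-oate
Product: 28 methyl (13S)-2α-acetoxy-3α-hydroxylabd-7-en-15-oate (CNP0571009.1)
Conditions: Ac2O (1.1 equiv), pyridine, CH2Cl2, 0 °C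
Reagents that add atoms: acetic anhydride CC(=O)OC(C)=O
Why: Kinetic acylation should select the equatorial C2 hydroxyl, because the axial C3 hydroxyl is neopentyl and shielded by the C4 gem-dimethyl group.

**Compound list**

1 | 3-(trimethylsilyl)prop-2-yn-1-ol | OCC#C[Si](C)(C)C | starting material
2 | (Z)-3-(trimethylsilyl)prop-2-en-1-ol | OC/C=C\[Si](C)(C)C | intermediate
3 | (Z)-3-bromo-1-(trimethylsilyl)prop-1-ene | BrC/C=C\[Si](C)(C)C | intermediate
4 | (R)-(−)-carvone | O=C1C(C)=CC[C@@H](C(C)=C)C1 | starting material
5 | kinetic (C1–C6) lithium enolate of carvone | [Li+].[O-]C1=C[C@H](C(C)=C)CC=C1C | intermediate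
6 | (5R,6S)-6-methylcarvone (trans; used with its C6 epimer) | O=C1C(C)=CC[C@@H](C(C)=C)[C@@H]1C | intermediate
7 | lithium enolate of 6-methylcarvone | [Li+].[O-]C1=C(C)[C@H](C(C)=C)CC=C1C | intermediate
8 | (5S,6S)-6-methyl-6-[(Z)-3-(trimethylsilyl)prop-2-en-1-yl]carvone (arm trans, methyl cis to isopropenyl) | O=C1C(C)=CC[C@@H](C(C)=C)[C@]1(C)C/C=C\[Si](C)(C)C | intermediate
9 | tertiary chloride: 5-(2-chloropropan-2-yl) analogue of 8 | O=C1C(C)=CC[C@@H](C(C)(C)Cl)[C@]1(C)C/C=C\[Si](C)(C)C | intermediate
10 | (4aS,8aS)-2,5,5,8a-tetramethyl-4a,5,8,8a-tetrahydronaphthalen-1(4H)-one (labdane C1–C10 core: 9-one, 2,7-diene, 5α-H, 10β-methyl) | O=C1C(C)=CC[C@H]2C(C)(C)C=CC[C@]12C | intermediate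
11 | 2α,3α-dihydroxy derivative of 10 (7-en-9-one) | O=C1C(C)=CC[C@H]2C(C)(C)[C@H](O)[C@H](O)C[C@]12C | intermediate
12 | 2α,3α-acetonide of 11 | O=C1C(C)=CC[C@H]2C(C)(C)[C@@H]3OC(C)(C)O[C@@H]3C[C@]12C | intermediate
13 | methyl (R)-3-methylglutarate (monomethyl ester) | OC(=O)C[C@@H](C)CC(=O)OC | starting material
14 | methyl (R)-5-hydroxy-3-methylpentanoate | OCC[C@@H](C)CC(=O)OC | intermediate
15 | methyl (R)-5-[(tert-butyldimethylsilyl)oxy]-3-methylpentanoate | CC(C)(C)[Si](C)(C)OCC[C@@H](C)CC(=O)OC | intermediate
16 | (S)-5-[(tert-butyldimethylsilyl)oxy]-3-methylpentan-1-ol | CC(C)(C)[Si](C)(C)OCC[C@@H](C)CCO | intermediate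
17 | (R)-tert-butyl[(5-iodo-3-methylpentyl)oxy]dimethylsilane | CC(C)(C)[Si](C)(C)OCC[C@@H](C)CCI | intermediate
18 | alkyllithium from 17 | CC(C)(C)[Si](C)(C)OCC[C@@H](C)CC[Li] | intermediate
19 | alkylcerium dichloride from 18 | CC(C)(C)[Si](C)(C)OCC[C@@H](C)CC[Ce](Cl)Cl | intermediate
20 | C9 tertiary allylic alcohol (7-ene, 9β-OH, side chain 9α, 15-OTBS, 2α,3α-acetonide) | CC(C)(C)[Si](C)(C)OCC[C@@H](C)CC[C@]1(O)C(C)=CC[C@H]2C(C)(C)[C@@H]3OC(C)(C)O[C@@H]3C[C@]12C | intermediate
21 | (13S)-15-[(tert-butyldimethylsilyl)oxy]-2α,3α-(isopropylidenedioxy)labd-8-en-7-one | CC(C)(C)[Si](C)(C)OCC[C@@H](C)CCC1=C(C)C(=O)C[C@H]2C(C)(C)[C@@H]3OC(C)(C)O[C@@H]3C[C@]12C | intermediate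
22 | lithium C7–C8 enolate (9α-H) from 21 | [Li+].CC(C)(C)[Si](C)(C)OCC[C@@H](C)CC[C@H]1C(C)=C([O-])C[C@H]2C(C)(C)[C@@H]3OC(C)(C)O[C@@H]3C[C@]12C | intermediate
23 | (13S)-15-[(tert-butyldimethylsilyl)oxy]-2α,3α-(isopropylidenedioxy)labd-7-en-7-yl trifluoromethanesulfonate | CC(C)(C)[Si](C)(C)OCC[C@@H](C)CC[C@H]1C(C)=C(OS(=O)(=O)C(F)(F)F)C[C@H]2C(C)(C)[C@@H]3OC(C)(C)O[C@@H]3C[C@]12C | intermediate
24 | (13S)-15-[(tert-butyldimethylsilyl)oxy]-2α,3α-(isopropylidenedioxy)labd-7-ene | CC(C)(C)[Si](C)(C)OCC[C@@H](C)CC[C@H]1C(C)=CC[C@H]2C(C)(C)[C@@H]3OC(C)(C)O[C@@H]3C[C@]12C | intermediate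
25 | (13S)-2α,3α-(isopropylidenedioxy)labd-7-en-15-ol | OCC[C@@H](C)CC[C@H]1C(C)=CC[C@H]2C(C)(C)[C@@H]3OC(C)(C)O[C@@H]3C[C@]12C | intermediate
26 | (13S)-2α,3α-(isopropylidenedioxy)labd-7-en-15-oic acid | OC(=O)C[C@@H](C)CC[C@H]1C(C)=CC[C@H]2C(C)(C)[C@@H]3OC(C)(C)O[C@@H]3C[C@]12C | intermediate
27 | methyl (13S)-2α,3α-dihydroxylabd-7-en-15-oate | COC(=O)C[C@@H](C)CC[C@H]1C(C)=CC[C@H]2C(C)(C)[C@H](O)[C@H](O)C[C@]12C | intermediate
28 | methyl (13S)-2α-acetoxy-3α-hydroxylabd-7-en-15-oate (CNP0571009.1) | COC(=O)C[C@@H](C)CC[C@H]1C(C)=CC[C@H]2C(C)(C)[C@H](O)[C@H](OC(C)=O)C[C@]12C | target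

**Step count and risks**

Total: 20 steps. Longest linear sequence: 15 steps (steps 1, 2, 4–8 and 13–20, counted from 1); 14 steps from carvone 4 and 12 from the half-ester 13.

The three steps most likely to fail:

Step 6. The tertiary cation may lose a proton, undergo a 1,2-hydride shift from C5, or the vinylsilane may be protodesilylated before ring A closes, so that ionization does not end in C3–C4 bond formation. The fallback sets out from 6 and comes back at 10 (bypassing 8 and 9), and makes the same C3–C4 bond with palladium instead of a carbocation. Commercial ethyl (Z)-3-iodoacrylate is reduced with i-Bu2AlH (CH2Cl2, −78 °C) to (Z)-3-iodoprop-2-en-1-ol F1, which CBr4/PPh3 converts into (Z)-3-bromo-1-iodoprop-1-ene F2. Alkylation of enolate 7 (made from 6 as in step 4) with F2 should give 6-[(Z)-3-iodoprop-2-en-1-yl]-6-methylcarvone F3 with the same facial preference. A reductive Heck cyclization (Pd(OAc)2, PPh3, HCO2Na, DMF, 80 °C) would then insert zerovalent palladium into the C3–I bond, add the vinylpalladium 6-exo-trig to the isopropenyl alkene (C3–C4 bond, quaternary C4) and reduce the resulting neopentyl alkylpalladium, which has no β-hydrogen, with formate to the second C4 methyl, giving 10.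

Step 15. Over-reduction of the ketone, incomplete sulfonylation of the hindered tetrasubstituted enolate after removal of ammonia, or insufficient facial selectivity in the protonation at C9 may erode the outcome. The fallback sets out from 21 and comes back at 24 (bypassing 23 and step 16). Luche reduction (NaBH4, CeCl3·7H2O, MeOH, −20 °C) should give the 7β allylic alcohol F4 by axial hydride delivery. Mitsunobu displacement with 2-nitrobenzenesulfonylhydrazide (PPh3, diethyl azodicarboxylate, N-methylmorpholine, −30 °C) would give with inversion the 7α N-sulfonylhydrazine F5, which on warming loses 2-nitrobenzenesulfinic acid to the 7α allylic diazene F6. Its retro-ene loss of N2 (Myers reductive 1,3-transposition) transfers hydrogen suprafacially to the α face of C9 and moves the alkene to C7=C8, giving 24 directly.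

Step 20. Discrimination between the two hydroxyls may be insufficient (over-acylation or acylation at C3), or base-mediated acyl migration may blur the result. The fallback sets out from 27 and comes back at 28, and replaces kinetic acylation by tin-templated acylation. Compound 27 is heated with Bu2SnO (MeOH, reflux) to the 2,3-O-dibutylstannylene acetal F7, in which the equatorial C2 oxygen is the more nucleophilic. Acetyl chloride (CH2Cl2, 0 °C) should then acylate O2 only, and aqueous work-up releases 28.

**Further compounds**

F1 | step 6 | (Z)-3-iodoprop-2-en-1-ol | OC/C=C\I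
F2 | step 6 | (Z)-3-bromo-1-iodoprop-1-ene | BrC/C=C\I
F3 | step 6 | 6-[(Z)-3-iodoprop-2-en-1-yl]-6-methylcarvone (arm trans to isopropenyl) | O=C1C(C)=CC[C@@H](C(C)=C)[C@]1(C)C/C=C\I
F4 | step 15 | (13S)-15-[(tert-butyldimethylsilyl)oxy]-2α,3α-(isopropylidenedioxy)labd-8-en-7β-ol | CC(C)(C)[Si](C)(C)OCC[C@@H](C)CCC1=C(C)[C@@H](O)C[C@H]2C(C)(C)[C@@H]3OC(C)(C)O[C@@H]3C[C@]12C
F5 | step 15 | 7α N-(2-nitrobenzenesulfonyl)hydrazine of the labd-8-ene | CC(C)(C)[Si](C)(C)OCC[C@@H](C)CCC1=C(C)[C@H](N(N)S(=O)(=O)c4ccccc4[N+](=O)[O-])C[C@H]2C(C)(C)[C@@H]3OC(C)(C)O[C@@H]3C[C@]12C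
F6 | step 15 | 7α allylic diazene of the labd-8-ene | CC(C)(C)[Si](C)(C)OCC[C@@H](C)CCC1=C(C)[C@H](N=N)C[C@H]2C(C)(C)[C@@H]3OC(C)(C)O[C@@H]3C[C@]12C
F7 | step 20 | 2,3-O-dibutylstannylene acetal of 27 | COC(=O)C[C@@H](C)CC[C@H]1C(C)=CC[C@H]2C(C)(C)[C@@H]3O[Sn](CCCC)(CCCC)O[C@@H]3C[C@]12C
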